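**Plan**

- Numbering (germacrane): C1 ketone, C2 furanone CH, C3 O-bearing furanone carbon, C4=C5 ring alkene, C6 lactone O–CH, C7 ring-fusion CH, C8 acyloxy CH, C9 CH2, C10 O-bearing quaternary carbon, C11–C13 methylene lactone.
- Cuts, in retrosynthetic order: furanone O–C3 bond with the C1 carbonyl (back to a ten-membered γ-hydroxy ynone); C2–C3 (back to an iodoalkyne/enal seco compound); C8–O acyl bond; C7–C8 (bromobutenolide plus alkynyl aldehyde); C7=C11 (ring-closing metathesis).
- Enabling feature: the furanone ring O–C3=C2–C1(=O)–C10 is the cyclodehydrated hydrate of a γ-hydroxy ynone C10(OH)–C1≡C2–C3(=O). C1–C2 can therefore be carried as an alkyne, whose sp carbon C2 is a nucleophile for a C3 aldehyde and strips transannular hydrogens from the carbocycle C1–C10; the Z C4=C5 alkene and the trans lactone at C6/C7 turn the two chain ends toward each other.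
- Forward order: butenolide ring (metathesis); Barbier union with the alkynyl aldehyde, which turns it into the methylene lactone; C8 ester; ten-membered carbocycle closed at C2–C3; furanone ring by transannular hydration and cyclisation.
- Stereochemistry: C6 by lipase resolution; C7 from C6 (addition anti to the C6 substituent on the butenolide); C8 by chair-controlled anti allylation, then Mitsunobu inversion; C10 from (R)-2-methylglycidol; Z C4=C5 from the ring of 4-methylfuran-2(5H)-one; E side-chain alkene from a stabilised Wittig reaction.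

Key step: step 17

**Route**

Step 1
Reactants: 1 4-methylfuran-2(5H)-one
Product: 3 rac-(Z)-2-methylhexa-2,5-diene-1,4-diol, via aluminium lactolate 2 (not isolated)
Conditions: iBu2AlH (1.1 equiv), CH2Cl2, −78 °C; then CH2=CHMgBr (3 equiv), THF, −78 → 0 °C; Rochelle salt work-up
Reagents that add atoms: vinylmagnesium bromide, C=C[Mg]Br
Why: One-pot partial reduction of the lactone and Grignard 1,2-addition to the aldehyde that the lactolate releases should open the ring, so that the cis relation of C3 and C6 in the butenolide becomes the Z C4=C5 alkene, with the C6 carbinol formed racemic.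

Step 2
Reactants: 3 rac-(Z)-2-methylhexa-2,5-diene-1,4-diol
Product: 4 rac-(Z)-6-[(tert-butyldimethylsilyl)oxy]-5-methylhexa-1,4-dien-3-ol
Conditions: TBSCl (1.05 equiv), imidazole, CH2Cl2, −20 °C
Reagents that add atoms: tert-butyldimethylsilyl chloride, CC(C)(C)[Si](C)(C)Cl
Why: Silyl ether formation should be selective for the primary allylic hydroxyl over the more hindered secondary bis-allylic one.

Step 3
Reactants: 4 rac-(Z)-6-[(tert-butyldimethylsilyl)oxy]-5-methylhexa-1,4-dien-3-ol
Product: 5 (S,Z)-6-[(tert-butyldimethylsilyl)oxy]-5-methylhexa-1,4-dien-3-ol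
Conditions: Novozym 435 (immobilised Candida antarctica lipase B), vinyl acetate, hexane, 30 °C, stopped near half conversion
Reagents that add atoms: none
Why: Lipase-catalysed kinetic resolution by transesterification should, following the Kazlauskas rule (large group the trisubstituted alkenyl, medium group vinyl), acetylate the (R)-alcohol and leave the (S)-alcohol, which carries the C6 configuration of the target.

Step 4
Reactants: 5 (S,Z)-6-[(tert-butyldimethylsilyl)oxy]-5-methylhexa-1,4-dien-3-ol; 6 2-(bromomethyl)acrylic acid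
Product: 7 (S,Z)-6-[(tert-butyldimethylsilyl)oxy]-5-methylhexa-1,4-dien-3-yl 2-(bromomethyl)acrylate
Conditions: N,N'-diisopropylcarbodiimide, DMAP (cat.), CH2Cl2, 0 °C
Reagents that add atoms: none
Why: Steglich-type carbodiimide esterification acylates the secondary alcohol without touching the C6 stereocenter.

Step 5
Reactants: 7 (S,Z)-6-[(tert-butyldimethylsilyl)oxy]-5-methylhexa-1,4-dien-3-yl 2-(bromomethyl)acrylate
Product: 8 (R)-3-(bromomethyl)-5-[(Z)-3-[(tert-butyldimethylsilyl)oxy]-2-methylprop-1-en-1-yl]furan-2(5H)-one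
Conditions: second-generation Grubbs catalyst RuCl2(=CHPh)(PCy3)(H2IMes) (5 mol %), CH2Cl2, 40 °C
Reagents that add atoms: none
Why: Ring-closing metathesis between the vinyl group and the 1,1-disubstituted acrylate should close the five-membered butenolide (C7=C11) with loss of ethylene, the trisubstituted C4=C5 alkene being too hindered to compete.

Step 6
Reactants: 9 (R)-2-methylglycidol
Product: 10 (S)-2-methylpent-4-ene-1,2-diol
Conditions: CH2=CHMgBr (3 equiv), CuI (10 mol %), THF, −30 → 0 °C
Reagents that add atoms: vinylmagnesium bromide, C=C[Mg]Br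
Why: Copper-catalysed Grignard opening of the epoxide at its unsubstituted CH2 carbon (SN2) leaves the quaternary stereocenter C10 untouched, the descriptor changing only through the priority order.

Step 7
Reactants: 10 (S)-2-methylpent-4-ene-1,2-diol
Product: 11 (S)-2-hydroxy-2-methylpent-4-enal
Conditions: SO3·pyridine, DMSO, iPr2NEt, CH2Cl2, 0 °C
Reagents that add atoms: none
Why: Parikh–Doering oxidation converts the primary alcohol to the aldehyde, while the tertiary hydroxyl cannot be oxidised and the quaternary C10 cannot epimerise.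

Step 8
Reactants: 11 (S)-2-hydroxy-2-methylpent-4-enal
Product: 12 (S)-3-methylhex-5-en-1-yn-3-ol
Conditions: dimethyl (1-diazo-2-oxopropyl)phosphonate, K2CO3, MeOH, 0 °C → rt
Reagents that add atoms: dimethyl (1-diazo-2-oxopropyl)phosphonate, COP(=O)(OC)C(=[N+]=[N-])C(C)=O
Why: Ohira–Bestmann homologation converts the non-enolisable aldehyde into the terminal alkyne C1≡C2 under mild conditions.

Step 9
Reactants: 12 (S)-3-methylhex-5-en-1-yn-3-ol
Product: 14 (S)-3-hydroxy-3-methylpent-4-ynal, via ozonide 13 (not isolated)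
Conditions: O3 (1 equiv), CH2Cl2, −78 °C; then Me2S, −78 °C → rt; used crude
Reagents that add atoms: ozone, [O-][O+]=O
Why: Ozonolysis with reductive work-up cleaves the terminal alkene much faster than the alkyne and should give the C8 aldehyde.

Step 10
Reactants: 15 (Z)-but-2-ene-1,4-diyl diacetate; 16 tert-butyl 2-(triphenyl-λ5-phosphanylidene)propanoate
Product: 19 tert-butyl (E)-4-acetoxy-2-methylbut-2-enoate, via ozonide 17 (not isolated), via 2-oxoethyl acetate 18 (not isolated)
Conditions: O3, CH2Cl2, −78 °C; PPh3; then 16 (2.1 equiv), −78 °C → rt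
Reagents that add atoms: none
Why: Ozonolysis of the symmetrical alkene gives two equivalents of aldehyde 18, and Wittig olefination with the stabilised α-methyl ylide should give the E trisubstituted enoate.

Step 11
Reactants: 19 tert-butyl (E)-4-acetoxy-2-methylbut-2-enoate
Product: 20 (E)-4-acetoxy-2-methylbut-2-enoic acid
Conditions: CF3CO2H, CH2Cl2, 0 °C → rt
Reagents that add atoms: none
Why: Acidolysis of the tert-butyl ester (loss of isobutene) frees the acid while the primary allylic acetate should survive.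

Step 12
Reactants: 8 (R)-3-(bromomethyl)-5-[(Z)-3-[(tert-butyldimethylsilyl)oxy]-2-methylprop-1-en-1-yl]furan-2(5H)-one; 14 (S)-3-hydroxy-3-methylpent-4-ynal
Product: 22 (4R,5R)-5-[(Z)-3-[(tert-butyldimethylsilyl)oxy]-2-methylprop-1-en-1-yl]-4-[(1S,3S)-1,3-dihydroxy-3-methylpent-4-yn-1-yl]-3-methylideneoxolan-2-one, via allylzinc bromide 21 (not isolated)
Conditions: Zn dust, THF/saturated aqueous NH4Cl, 0 °C → rt
Reagents that add atoms: none
Why: In this zinc-mediated Barbier allylation the allylzinc should add through ring carbon C7 (SE2′) in a Zimmerman–Traxler chair on the butenolide face opposite the C6 substituent, which sets C7 trans to C6 and, because the ring holds C6 trans to the CH2Zn group, gives the anti adduct with the (8S) carbinol.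

Step 13
Reactants: 22 the Barbier adduct; 20 (E)-4-acetoxy-2-methylbut-2-enoic acid
Product: 23 (1R,3S)-1-[(2R,3R)-2-[(Z)-3-[(tert-butyldimethylsilyl)oxy]-2-methylprop-1-en-1-yl]-4-methylidene-5-oxooxolan-3-yl]-3-hydroxy-3-methylpent-4-yn-1-yl (E)-4-acetoxy-2-methylbut-2-enoate
Conditions: PPh3, diisopropyl azodicarboxylate, THF, 0 °C → rt
Reagents that add atoms: none
Why: Mitsunobu esterification should displace the activated C8 hydroxyl by the carboxylate of 20 with SN2 inversion, giving the (8R) ester of the target, while the tertiary C10 hydroxyl cannot react.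

Step 14
Reactants: 23 the C8 ester with terminal alkyne
Product: 24 the corresponding 1-iodoalkyne, (1R,3S)-1-[(2R,3R)-2-[(Z)-3-[(tert-butyldimethylsilyl)oxy]-2-methylprop-1-en-1-yl]-4-methylidene-5-oxooxolan-3-yl]-3-hydroxy-5-iodo-3-methylpent-4-yn-1-yl (E)-4-acetoxy-2-methylbut-2-enoate
Conditions: N-iodosuccinimide, AgNO3 (10 mol %), acetone, rt, dark
Reagents that add atoms: N-iodosuccinimide, O=C1CCC(=O)N1I
Why: Silver-catalysed electrophilic iodination of the terminal alkyne (through the silver acetylide) should give the iodoalkyne without touching the alkenes.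

Step 15
Reactants: 24 the iodoalkyne silyl ether
Product: 25 (1R,3S)-3-hydroxy-1-[(2R,3R)-2-[(Z)-3-hydroxy-2-methylprop-1-en-1-yl]-4-methylidene-5-oxooxolan-3-yl]-5-iodo-3-methylpent-4-yn-1-yl (E)-4-acetoxy-2-methylbut-2-enoate
Conditions: HF·pyridine, pyridine, THF, 0 °C
Reagents that add atoms: none
Why: Fluoride-mediated desilylation removes the only silyl ether and frees the C3 primary alcohol.

Step 16
Reactants: 25 the C3 allylic alcohol
Product: 26 (1R,3S)-3-hydroxy-5-iodo-3-methyl-1-[(2R,3R)-4-methylidene-2-[(Z)-2-methyl-3-oxoprop-1-en-1-yl]-5-oxooxolan-3-yl]pent-4-yn-1-yl (E)-4-acetoxy-2-methylbut-2-enoate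
Conditions: MnO2, CH2Cl2, rt
Reagents that add atoms: none
Why: Allylic oxidation with MnO2 acts only on the primary allylic alcohol and, being neutral, should give the enal without Z to E isomerisation.

Step 17
Reactants: 26 the iodoalkyne enal
Product: 28 (6R,7R,8R,10S)-8-[(E)-4-acetoxy-2-methylbut-2-enoyloxy]-3,10-dihydroxygermacra-4Z,11(13)-dien-1-yn-12,6-olide (C3 epimers), via alkynylchromium dichloride 27 (not isolated)
Conditions: CrCl2 (8 equiv), NiCl2 (2 mol %), degassed THF/DMF, rt, slow addition of 26 to 0.002 M final concentration; aqueous work-up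
Reagents that add atoms: none
Why: Two equivalents of divalent chromium (nickel-assisted) insert into the C2–I bond to give the alkynylchromium 27 (trivalent chromium), whose sp carbon C2 adds to the C3 aldehyde in a Nozaki–Hiyama–Kishi reaction, forming C2–C3 and closing the carbocycle C1–C10. The closest known reaction type is the intramolecular Nozaki–Hiyama–Kishi coupling of iodoalkynes with aldehydes used to close strained nine- and ten-membered cycloalkynes of the enediyne class. The ten-membered ring closes in the 10-exo-trig mode (the C=O lies outside the forming ring); closure is helped by the Z C4=C5 alkene and the trans-fused lactone, which turn the aldehyde back toward the C8–C10 arm, and by the two sp carbons, which take transannular hydrogens out of the ring. The new C3 carbinol is not controlled and need not be, since step 18 oxidises it. The step needs chemoselectivity for the aldehyde over the lactone, the two enoates and the allylic acetate, which the low basicity and carbonyl selectivity of organochromium reagents should give, and cyclisation over oligomerisation, which slow addition at high dilution secures.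

Step 18
Reactants: 28 the ten-membered propargylic alcohol
Product: 29 (6R,7R,8R,10S)-8-[(E)-4-acetoxy-2-methylbut-2-enoyloxy]-10-hydroxy-3-oxogermacra-4Z,11(13)-dien-1-yn-12,6-olide
Conditions: Dess–Martin periodinane, NaHCO3, CH2Cl2, 0 °C
Reagents that add atoms: none
Why: Dess–Martin oxidation of the doubly activated (allylic and propargylic) alcohol should give the cross-conjugated ynone and removes the C3 stereocenter.

Step 19
Reactants: 29 the ten-membered γ-hydroxy ynone
Product: 31 CNP0387534.1, via 1,3-diketone 30 (not isolated)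
Conditions: (4-CF3C6H4)3PAuCl (5 mol %), AgOTf (5 mol %), toluene containing H2O (2 equiv), rt
Reagents that add atoms: water, O
Why: Gold-catalysed hydration of the ynone at C1 (π-activation of the alkyne by monovalent gold, conjugate attack of water) should give the 1,3-diketone, whose C3 carbonyl is attacked transannularly by the C10 hydroxyl (5-exo-trig) and loses water, the known cyclisation of γ-hydroxy alkynones to 3(2H)-furanones, with no stereocenter affected.

**Compound list**

1 | 4-methylfuran-2(5H)-one | CC1=CC(=O)OC1 | starting material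
2 | diisobutylaluminium 4-methyl-2,5-dihydrofuran-2-olate (aluminium lactolate, racemic) | CC1=CC(O[Al](CC(C)C)CC(C)C)OC1 | intermediate
3 | rac-(Z)-2-methylhexa-2,5-diene-1,4-diol | OC/C(C)=C\C(O)C=C | intermediate
4 | rac-(Z)-6-[(tert-butyldimethylsilyl)oxy]-5-methylhexa-1,4-dien-3-ol | CC(C)(C)[Si](C)(C)OC/C(C)=C\C(O)C=C | intermediate
5 | (S,Z)-6-[(tert-butyldimethylsilyl)oxy]-5-methylhexa-1,4-dien-3-ol | CC(C)(C)[Si](C)(C)OC/C(C)=C\[C@@H](O)C=C | intermediate
6 | 2-(bromomethyl)acrylic acid | C=C(CBr)C(=O)O | starting material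
7 | (S,Z)-6-[(tert-butyldimethylsilyl)oxy]-5-methylhexa-1,4-dien-3-yl 2-(bromomethyl)acrylate | CC(C)(C)[Si](C)(C)OC/C(C)=C\[C@@H](OC(=O)C(=C)CBr)C=C | intermediate
8 | (R)-3-(bromomethyl)-5-[(Z)-3-[(tert-butyldimethylsilyl)oxy]-2-methylprop-1-en-1-yl]furan-2(5H)-one | CC(C)(C)[Si](C)(C)OC/C(C)=C\[C@H]1OC(=O)C(CBr)=C1 | intermediate
9 | (R)-2-methylglycidol, (R)-(2-methyloxiran-2-yl)methanol | C[C@@]1(CO)CO1 | starting material
10 | (S)-2-methylpent-4-ene-1,2-diol | C[C@@](O)(CO)CC=C | intermediate
11 | (S)-2-hydroxy-2-methylpent-4-enal | C[C@@](O)(C=O)CC=C | intermediate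
12 | (S)-3-methylhex-5-en-1-yn-3-ol | C[C@@](O)(C#C)CC=C | intermediate
13 | (2S)-2-methyl-1-(1,2,4-trioxolan-3-yl)but-3-yn-2-ol (ozonide of 12) | C[C@@](O)(C#C)CC1OCOO1 | intermediate
14 | (S)-3-hydroxy-3-methylpent-4-ynal | C[C@@](O)(C#C)CC=O | intermediate
15 | (Z)-but-2-ene-1,4-diyl diacetate | CC(=O)OC/C=C\COC(C)=O | starting material
16 | tert-butyl 2-(triphenyl-λ5-phosphanylidene)propanoate | CC(=P(c1ccccc1)(c1ccccc1)c1ccccc1)C(=O)OC(C)(C)C | starting material
17 | (1,2,4-trioxolane-3,5-diyl)dimethanediyl diacetate (ozonide of 15) | CC(=O)OCC1OC(COC(C)=O)OO1 | intermediate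
18 | 2-oxoethyl acetate | CC(=O)OCC=O | intermediate
19 | tert-butyl (E)-4-acetoxy-2-methylbut-2-enoate | CC(=O)OC/C=C(\C)C(=O)OC(C)(C)C | intermediate
20 | (E)-4-acetoxy-2-methylbut-2-enoic acid | CC(=O)OC/C=C(\C)C(=O)O | intermediate
21 | {[(5R)-5-[(Z)-3-[(tert-butyldimethylsilyl)oxy]-2-methylprop-1-en-1-yl]-2-oxo-2,5-dihydrofuran-3-yl]methyl}zinc bromide | CC(C)(C)[Si](C)(C)OC/C(C)=C\[C@H]1OC(=O)C(C[Zn]Br)=C1 | intermediate
22 | (4R,5R)-5-[(Z)-3-[(tert-butyldimethylsilyl)oxy]-2-methylprop-1-en-1-yl]-4-[(1S,3S)-1,3-dihydroxy-3-methylpent-4-yn-1-yl]-3-methylideneoxolan-2-one | C=C1C(=O)O[C@H](/C=C(/C)CO[Si](C)(C)C(C)(C)C)[C@H]1[C@@H](O)C[C@](C)(O)C#C | intermediate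
23 | (1R,3S)-1-[(2R,3R)-2-[(Z)-3-[(tert-butyldimethylsilyl)oxy]-2-methylprop-1-en-1-yl]-4-methylidene-5-oxooxolan-3-yl]-3-hydroxy-3-methylpent-4-yn-1-yl (E)-4-acetoxy-2-methylbut-2-enoate | C=C1C(=O)O[C@H](/C=C(/C)CO[Si](C)(C)C(C)(C)C)[C@H]1[C@H](OC(=O)/C(C)=C/COC(C)=O)C[C@](C)(O)C#C | intermediate
24 | (1R,3S)-1-[(2R,3R)-2-[(Z)-3-[(tert-butyldimethylsilyl)oxy]-2-methylprop-1-en-1-yl]-4-methylidene-5-oxooxolan-3-yl]-3-hydroxy-5-iodo-3-methylpent-4-yn-1-yl (E)-4-acetoxy-2-methylbut-2-enoate | C=C1C(=O)O[C@H](/C=C(/C)CO[Si](C)(C)C(C)(C)C)[C@H]1[C@H](OC(=O)/C(C)=C/COC(C)=O)C[C@](C)(O)C#CI | intermediate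
25 | (1R,3S)-3-hydroxy-1-[(2R,3R)-2-[(Z)-3-hydroxy-2-methylprop-1-en-1-yl]-4-methylidene-5-oxooxolan-3-yl]-5-iodo-3-methylpent-4-yn-1-yl (E)-4-acetoxy-2-methylbut-2-enoate | C=C1C(=O)O[C@H](/C=C(/C)CO)[C@H]1[C@H](OC(=O)/C(C)=C/COC(C)=O)C[C@](C)(O)C#CI | intermediate
26 | (1R,3S)-3-hydroxy-5-iodo-3-methyl-1-[(2R,3R)-4-methylidene-2-[(Z)-2-methyl-3-oxoprop-1-en-1-yl]-5-oxooxolan-3-yl]pent-4-yn-1-yl (E)-4-acetoxy-2-methylbut-2-enoate | C=C1C(=O)O[C@H](/C=C(/C)C=O)[C@H]1[C@H](OC(=O)/C(C)=C/COC(C)=O)C[C@](C)(O)C#CI | intermediate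
27 | alkynylchromium dichloride of 26 (C2–CrCl2 in place of C2–I) | C=C1C(=O)O[C@H](/C=C(/C)C=O)[C@H]1[C@H](OC(=O)/C(C)=C/COC(C)=O)C[C@](C)(O)C#C[Cr](Cl)Cl | intermediate
28 | (6R,7R,8R,10S)-8-[(E)-4-acetoxy-2-methylbut-2-enoyloxy]-3,10-dihydroxygermacra-4Z,11(13)-dien-1-yn-12,6-olide (mixture of C3 epimers) | C=C1C(=O)O[C@@H]2/C=C(/C)C(O)C#C[C@@](C)(O)C[C@@H](OC(=O)/C(C)=C/COC(C)=O)[C@@H]12 | intermediate
29 | (6R,7R,8R,10S)-8-[(E)-4-acetoxy-2-methylbut-2-enoyloxy]-10-hydroxy-3-oxogermacra-4Z,11(13)-dien-1-yn-12,6-olide | C=C1C(=O)O[C@@H]2/C=C(/C)C(=O)C#C[C@@](C)(O)C[C@@H](OC(=O)/C(C)=C/COC(C)=O)[C@@H]12 | intermediate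
30 | (6R,7R,8R,10S)-8-[(E)-4-acetoxy-2-methylbut-2-enoyloxy]-10-hydroxy-1,3-dioxogermacra-4Z,11(13)-dien-12,6-olide | C=C1C(=O)O[C@@H]2/C=C(/C)C(=O)CC(=O)[C@@](C)(O)C[C@@H](OC(=O)/C(C)=C/COC(C)=O)[C@@H]12 | intermediate
31 | CNP0387534.1, (6R,7R,8R,10S)-8-[(E)-4-acetoxy-2-methylbut-2-enoyloxy]-1-oxo-3,10-epoxygermacra-2,4Z,11(13)-trien-12,6-olide | C=C1C(=O)O[C@@H]2/C=C(/C)C3=CC(=O)[C@](C)(C[C@@H](OC(=O)/C(C)=C/COC(C)=O)[C@@H]12)O3 | target

**Step count**

Total: 19 steps. Longest linear sequence: 13 steps (steps 1–5, then 12–19).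

**Steps most likely to fail, with fallbacks**

Step 17. The seco compound may oligomerise, or the linear alkynylchromium end may fail to reach the C3 aldehyde across the forming ten-membered ring. The fallback replaces the sp nucleophile by a bent sp3 enolate and sets out from 23. Gold-catalysed Markovnikov hydration of the terminal alkyne ((Ph3P)AuNTf2, aqueous dioxane) would give the α-hydroxy methyl ketone (1R,3S)-1-[(2R,3R)-2-[(Z)-3-[(tert-butyldimethylsilyl)oxy]-2-methylprop-1-en-1-yl]-4-methylidene-5-oxooxolan-3-yl]-3-hydroxy-3-methyl-4-oxopentyl (E)-4-acetoxy-2-methylbut-2-enoate F1. HF·pyridine would free its primary alcohol F2, and MnO2 would give the keto enal F3. Soft enolisation of the methyl ketone (Bu2BOTf, iPr2NEt, CH2Cl2, −78 °C, high dilution, non-oxidative work-up) would then close C2–C3 by an intramolecular boron aldol reaction to the ten-membered β-hydroxy ketone F4. Dess–Martin oxidation of F4 gives the 1,3-diketone 30, where the fallback comes back to the route; 30 closes to 31 as in step 19, for which mild acid alone suffices.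

Step 13. Displacement at the hindered C8 may lose out to E2 elimination toward C7, or to acyl migration of the free C8 hydroxyl onto the lactone carbonyl before activation; the step also rests on the anti selectivity of step 12. The fallback inverts C8 by oxidation and reagent-controlled reduction and sets out from 22. Dess–Martin oxidation (cold, neutral, to avoid migration of the exocyclic alkene) would give the C8 ketone (4S,5R)-5-[(Z)-3-[(tert-butyldimethylsilyl)oxy]-2-methylprop-1-en-1-yl]-4-[(S)-3-hydroxy-3-methylpent-4-ynoyl]-3-methylideneoxolan-2-one F5. Reduction with (S)-2-methyl-CBS-oxazaborolidine and catecholborane at −78 °C, with ring carbon C7 as the large group, should give the (8R)-alcohol F6, the C8 epimer of 22. Yamaguchi esterification of F6 with acid 20 (2,4,6-trichlorobenzoyl chloride, Et3N, DMAP), with retention, comes back to the route at 23. This path also takes both C8 epimers from step 12.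

Step 19. The gold catalyst may be held up by the other π-systems, the Z enone may isomerise, or hydration may stop before the transannular closure. The fallback delivers the oxygen at C1 through a stoichiometric amine adduct and sets out from 29. Excess diethylamine in ethanol would add to the ynone at C1 and, reversibly, to the methylene lactone, giving the bis-adduct F7 (C1 enaminone, 13-diethylamino-11,13-dihydro lactone). Aqueous acetic acid would hydrolyse the enaminone with closure of the furanone to F8, the 13-diethylamino-11,13-dihydro derivative of 31. Quaternisation with MeI and elimination with NaHCO3 restores the methylene group and comes back to the route at 31.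

**Further compounds**

F1 | step 17 | (1R,3S)-1-[(2R,3R)-2-[(Z)-3-[(tert-butyldimethylsilyl)oxy]-2-methylprop-1-en-1-yl]-4-methylidene-5-oxooxolan-3-yl]-3-hydroxy-3-methyl-4-oxopentyl (E)-4-acetoxy-2-methylbut-2-enoate | C=C1C(=O)O[C@H](/C=C(/C)CO[Si](C)(C)C(C)(C)C)[C@H]1[C@H](OC(=O)/C(C)=C/COC(C)=O)C[C@](C)(O)C(C)=O
F2 | step 17 | (1R,3S)-3-hydroxy-1-[(2R,3R)-2-[(Z)-3-hydroxy-2-methylprop-1-en-1-yl]-4-methylidene-5-oxooxolan-3-yl]-3-methyl-4-oxopentyl (E)-4-acetoxy-2-methylbut-2-enoate | C=C1C(=O)O[C@H](/C=C(/C)CO)[C@H]1[C@H](OC(=O)/C(C)=C/COC(C)=O)C[C@](C)(O)C(C)=O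
F3 | step 17 | (1R,3S)-3-hydroxy-3-methyl-1-[(2R,3R)-4-methylidene-2-[(Z)-2-methyl-3-oxoprop-1-en-1-yl]-5-oxooxolan-3-yl]-4-oxopentyl (E)-4-acetoxy-2-methylbut-2-enoate | C=C1C(=O)O[C@H](/C=C(/C)C=O)[C@H]1[C@H](OC(=O)/C(C)=C/COC(C)=O)C[C@](C)(O)C(C)=O
F4 | step 17 | (6R,7R,8R,10S)-8-[(E)-4-acetoxy-2-methylbut-2-enoyloxy]-3,10-dihydroxy-1-oxogermacra-4Z,11(13)-dien-12,6-olide (C3 epimers) | C=C1C(=O)O[C@@H]2/C=C(/C)C(O)CC(=O)[C@@](C)(O)C[C@@H](OC(=O)/C(C)=C/COC(C)=O)[C@@H]12
F5 | step 13 | (4S,5R)-5-[(Z)-3-[(tert-butyldimethylsilyl)oxy]-2-methylprop-1-en-1-yl]-4-[(S)-3-hydroxy-3-methylpent-4-ynoyl]-3-methylideneoxolan-2-one | C=C1C(=O)O[C@H](/C=C(/C)CO[Si](C)(C)C(C)(C)C)[C@H]1C(=O)C[C@](C)(O)C#C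
F6 | step 13 | (4R,5R)-5-[(Z)-3-[(tert-butyldimethylsilyl)oxy]-2-methylprop-1-en-1-yl]-4-[(1R,3S)-1,3-dihydroxy-3-methylpent-4-yn-1-yl]-3-methylideneoxolan-2-one | C=C1C(=O)O[C@H](/C=C(/C)CO[Si](C)(C)C(C)(C)C)[C@H]1[C@H](O)C[C@](C)(O)C#C
F7 | step 19 | (6R,7R,8R,10S)-8-[(E)-4-acetoxy-2-methylbut-2-enoyloxy]-1,13-bis(diethylamino)-10-hydroxy-3-oxogermacra-1,4Z-dien-12,6-olide (C11 epimers) | CCN(CC)CC1C(=O)O[C@@H]2/C=C(/C)C(=O)C=C(N(CC)CC)[C@@](C)(O)C[C@@H](OC(=O)/C(C)=C/COC(C)=O)[C@@H]12
F8 | step 19 | (6R,7R,8R,10S)-8-[(E)-4-acetoxy-2-methylbut-2-enoyloxy]-13-diethylamino-1-oxo-3,10-epoxygermacra-2,4Z-dien-12,6-olide (C11 epimers) | CCN(CC)CC1C(=O)O[C@@H]2/C=C(/C)C3=CC(=O)[C@](C)(C[C@@H](OC(=O)/C(C)=C/COC(C)=O)[C@@H]12)O3
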